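The runs are calculated from invented constants; noise was put on by code.

1. The mM, not the percent, is the unit in which the earlier runs compare. Multiplied by its charge, spring gains 0.319 mM/h of product between 3.00 h and 8.00 h, and noon gains 0.326 mM/h, about the same, despite different charges of solid substrate (apparent zero order in the solid). Their mean, 0.322 mM/h, is the molar pace: product gained per hour, in mM, as read from these two runs at 0.12 mM of free catalyst.

the same everywhere: gas phase 1.6 mM (held)

| run | solid substrate | free catalyst | remark | time |
|---|---|---|---|---|
| spring | 28 mM | 0.12 mM | run made earlier |  |
| noon | 44 mM | 0.12 mM | run made earlier |  |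
| autumn | 20 mM | 0.24 mM | run made earlier |  |
| flask | 20 mM | 0.12 mM |  | 12 h |

| run | time / h | product / % |
|---|---|---|
| spring | 1.33 | 0 |
| spring | 3.00 | 3.8 |
| spring | 4.00 | 5.9 |
| spring | 6.00 | 6.5 |
| spring | 8.00 | 9.5 |
| noon | 1.33 | 0 |
| noon | 3.00 | 1.1 |
| noon | 4.00 | 2.8 |
| noon | 6.00 | 3.2 |
| noon | 8.00 | 4.8 |
| autumn | 1.33 | 3.1 |
| autumn | 3.00 | 7.1 |
| autumn | 4.00 | 7.3 |
| autumn | 6.00 | 11.7 |
| autumn | 8.00 | 17.2 |

(readings scatter by 1 percentage point)

- solid, in amounts per volume of the solution: solid substrate
- at the start none of the gas phase is in solution
- at the start none of the solid substrate is in solution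

- maple: doubling the solubility of the solid substrate, all else as stated
- cedar: doubling the saturation concentration of gas phase, all else as stated
- oak: doubling the transfer coefficient of the gas phase, all else as stated
- birch: doubling the dissolution coefficient of the solid substrate, all else as stated

- amount of product at 12 h, in percent of the solid substrate charged
- the change that raises the amount of product at 12 h, in percent of the solid substrate charged most ("none" if none brings more than 2 percentage points) (maple / cedar / oak / birch / none)
- amount of product at 12 h, in percent of the solid substrate charged, after birch

2. First way, my own: spring and noon average 2.39 mM at 8.00 h. Held flat up to 12 h, the molar pace takes the flask to 3.68 mM, or 18.4 %.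

3. Second way: autumn has the flask's solid charge, gains 0.404 mM/h, and carries more catalyst. Extended the same way and scaled by the catalyst ratio 0.500, it gives 2.53 mM, or 12.6 %.

4. The two part, so the scaling is tested at 8.00 h: it predicts 1.72 mM, while spring and noon read 2.39 mM, a gap wider than the 0.440 mM that one point of scatter means on a noon reading. The scaling reads low there, so the second way is the one that cheats. I commit to the first, which assumes a flat pace past the last reading, and it ranks no change.

5. The forecast, slightly above my number, gives 19 %, cedar as the best change, and 21 % after birch, holding that “a supply step also limits the rate”.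

6. The flask gives 15.5 %, and 23.1 % after birch. The best change is maple, worth 15 percentage points against 6.3 points for cedar.

    2 free catalyst ⇌ resting dimer, settled at all times (K = 3210 /M)
    starting material + dissolved gas + free catalyst → free catalyst + product (k = 1.02 × 10⁵ /M²/min)
    gas phase ⇌ dissolved gas, rate k3*(csat - [dissolved gas]) (kL = 0.0671 /min)
    free catalyst → spent catalyst (k = 0.00446 /min)
    solid substrate ⇌ starting material, rate k5*(cs5 - [starting material]) while solid is left; crystals form when [starting material] > cs5 (solubility = 2.60 mM, k = 0.00423 /min)

In the flask, product rose at 0.338 mM/h between 1.20 h and 6.00 h, close to the molar pace of 0.322 mM/h, then slowed to 0.209 mM/h up to 12.0 h, while free catalyst, with a half-life of 2.6 h by its own decay alone, shorter than the 12 h asked, fell from 25.1 % to 6.68 % of its charge. The neighbour charged with 0.20 mM of free catalyst reached 20.5 %, a mean pace over the 12 h of 0.342 mM/h, against 0.258 mM/h for the flask.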